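Readings and results are simulated with constants of no real substance, and the scatter is random.

1. A small charge of X makes D, and in the dawn run its crystals L read at most 1.0 %, while the summer run ends with 17.5 %. Whether the flask between them grows L is the question.

| setting | dawn | summer | flask |
|---|---|---|---|
| X | 0.060 M | 0.24 M | 0.12 M |
| remark | run made earlier | run made earlier |  |
| time |  |  | 30 h |

- dawn (time / h: D / %, L / %): 8.00: 28.7, 0; 15.0: 39.1, 1.0; 20.0: 41.0, 0; 30.0: 43.9, 0; 40.0: 45.4, 0.3
- summer (time / h: D / %, L / %): 3.00: 13.3, 0.7; 5.00: 22.3, 0; 10.0: 31.7, 2.4; 20.0: 42.8, 12.6; 40.0: 47.0, 17.5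

(scatter of a reading: 0.5 percentage points)

- amounts and yields of D count L too
- given per volume of solution although it is solid: L
- the numbers in the tables scatter with a standard deviation of 0.5 percentage points

- amount of D and L together at 30 h, in percent of the X charged
- concentration of D in solution at 30 h, in percent of saturation

2. Charge: y, the total of D and L, moves little with it. At 40.0 h the two runs differ by 1.6 points, though their charges differ by a factor of 4.00. Saturation, which is y times the charge over the solubility, follows the charge in full, and the charge is given.
3. Time: a small error costs little, since dawn climbs 4.4 points from 20.0 h to 40.0 h.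
4. Solubility S: this must be known well, since it enters the saturation in full.
5. Summer D minus L, over its last three readings, averages 0.0712 M, read as S. With c0 the charge of X, S/c0 = 59.3 %: the ceiling C, the share of the charge that solution holds dissolved at saturation.
6. Joining the ends: at 30 h dawn reads 43.9 % and summer, midway between readings, 44.9 %. The flask's charge is their geometric middle, 0.120 M, so the mean gives y = 44.4 %. That is under C, so no L is expected, and y/C = 74.8 % of saturation.
7. The forecast says 44.5 % and 75 %, with “no crystals form”.
8. The flask gives 43.6 % and 74.7 % of saturation, with y under C and L at 0 %. It also holds a further product Z at 34.2 %, which the readings do not show.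

    X ⇌ D (K = 4.00, k = 1.60 × 10⁻⁵ /s)
    X ⇌ Z (K = 120, k = 9.50 × 10⁻⁶ /s)
    X ⇌ J (K = 30.0, k = 6.80 × 10⁻⁸ /s)
    L ⇌ D, rate k4*(cs4 - [D]) while solid is left; crystals form when [D] > cs4 (solubility = 0.0700 M, k = 4.30 × 10⁻⁴ /s)
    X ⇌ G (K = 0.500, k = 6.30 × 10⁻⁶ /s)

The neighbour flask has the same charge but is read at 12 h. Dawn, interpolated between its readings, gives 34.6 %, and summer gives 33.9 %. Their mean is 34.3 %, under C, which is 57.8 % of saturation with no L expected. That neighbour flask gives y = 35.2 %, with L at 0 %.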